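Follow one molecule of target.

| flask | substrate | other conformer | remark | time |
|---|---|---|---|---|
| east | 1.4 M | 0.25 M (fed, over 1.0 h) | run made earlier |  |
| north-east | 2.2 M | 0.25 M (fed, over 1.0 h) | run made earlier |  |
| west | 1 M | 0.38 M (fed, over 1.0 h) | run made earlier |  |
| flask | 1.0 M | 0.250 M (fed, over 1.0 h) |  | 12 h |

- east (time / h: target / %, over-reaction product / %): 1.50: 3.2, 0; 3.00: 5.4, 1.4; 5.00: 8.8, 6.7; 6.00: 7.6, 7.2; 8.00: 9.3, 11.3; 10.0: 9.6, 15.8; 12.0: 6.8, 18.6
- north-east (time / h: target / %, over-reaction product / %): 0.667: 1.5, 0; 2.00: 4.8, 1.6; 3.00: 5.8, 1.8; 5.00: 6.9, 5.2; 8.00: 8.5, 9.7; 10.0: 8.1, 14.3; 12.0: 8.5, 17.4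
- west (time / h: target / %, over-reaction product / %): 1.00: 2.1, 1.7; 2.00: 4.9, 0; 3.00: 5.1, 2.9; 6.00: 8.6, 7.0; 12.0: 7.2, 19.6

(standard deviation of a reading: 1 percentage point)



- amount of target in the flask at 12 h, in percent of the substrate and other conformer together charged
- amount of over-reaction product in the flask at 12 h, in percent of the substrate and other conformer together charged
- amount of isomer of the product B in the flask at 12 h, in percent of the substrate and other conformer together charged

In these flasks substrate feeds target, and target appears to pass on to over-reaction product, which lags behind it: in the east run at 1.50 h, target reads 3.2% and over-reaction product 0%. The quantity to carry is the leak, an apparent first-order rate constant: over-reaction product gained per hour for each unit of target standing in the flask. Between 6.00 h and 12.0 h, the east run gains 11 percentage points on a mean target of 8.33%, so the leak reads 0.228 h⁻¹, with the scatter of those readings.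

A target molecule therefore has a half-life of 3.04 h at this fork. The ladder starts with the feed, which ends at 1.0 h, sooner than that half-life. The leak comes next, and the run lasts 3.95 of its half-lives. The half-life is shorter than the run, and between 5.00 h and 12.0 h the east run reads target at 8.8% and then 6.8%, while over-reaction product goes from 6.7% to 18.6%. At 12.0 h, the readings of these two species add up to a quarter of the east charge.

The reckoning here starts from the west run, which has the flask's substrate: 7.0% over-reaction product at 6.00 h, plus the leak on its mean target, gives 17.8% for the flask. Isomer of the product B has no reading. The forecast is higher on over-reaction product, at 19%, with target 8% and isomer of the product B 6%, of which it says “this is only a guess”.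

The flask gives target 9.41%, over-reaction product 19.6% and isomer of the product B 20.8%.

    substrate ⇌ other conformer (K = 0.0200, k = 0.324 h⁻¹)
    substrate → target (k = 0.0860 h⁻¹)
    other conformer → isomer of the product A (k = 0.852 h⁻¹)
    target → over-reaction product (k = 0.223 h⁻¹)
    substrate + target → side product (k = 0.115 M⁻¹ h⁻¹)
    target ⇌ isomer of the product B (K = 2.20, k = 4.07 h⁻¹)

Isomer of the product B stands 15 points above the forecast, at twice the target. In this flask, over-reaction product holds 7.28% at 6.00 h; the leak on a mean target of 8.92% carries it to 19.5% at 12 h, and the flask holds 19.6%. The neighbouring flask, stopped at 8.0 h, has a mean target of 8.80% from 6.00 h on. The leak then gives 11.3%, and that flask holds 11.2%.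

The readings are calculated on assumed constants.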